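## Retrosynthetic overview

1. Last bond, C12–C13: a photochemical Ni–H decarboxylative syn-hydroalkylation joins a C1–C12 methyl-alkynol to a C13–C19 acetoxy-lactone acid and creates the 11E alkene in the same step.
2. C1–C12 alkynol: the C8–C9 bond comes from Ni-electrochemical decarboxylative alkenylation of L-malic acid acetonide (C10 bought) with an (E)-2-iodoalkene; the dioxolanone C=O is then converted to C≡C–CH3.
3. C13–C19 acid: from D-glutamic acid 5-tert-butyl ester (C15 bought; the side-chain CO2H is the later radical handle) via an α-hydroxy γ-keto ester; chelate-controlled MeMgBr addition sets C16 and closes the lactone.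
4. Rings: the furan is bought intact; the γ-butyrolactone is the only ring made (step 9), before fragment union.

Numbering used: furan C1–C4, chain C5 (furyl-CH2) to C19 (lactone C=O); C10 = carbinol, C15 = CHOAc, C16 = quaternary lactone carbon. The target SMILES corresponds to 10S,15R,16S with 7E,11E.

Assumption: N-hydroxyphthalimide (NHPI) redox-active esters are generated in situ in steps 1, 3 and 11 and are not counted or numbered; commercial reagents that deliver atoms are numbered as starting materials.

## Route

Step 1
Reactants: 1, 3-(furan-3-yl)propanoic acid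
Product: 3, 3-(pent-3-yn-1-yl)furan
Conditions: NHPI, DIC, CH2Cl2, rt (ester in situ); then MeC≡CZnCl (from 2 + ZnCl2), NiCl2·6H2O (20 mol%), 2,2'-bipyridine, THF/DMF, rt
Reagents that add atoms: 2, prop-1-yn-1-ylmagnesium bromide, CC#C[Mg]Br
Why: Ni-catalysed decarboxylative alkynylation (radical Negishi-type coupling of a redox-active ester with an alkynylzinc) replaces CO2H by the propynyl group; no stereochemistry is involved.

Step 2
Reactants: 3, 3-(pent-3-yn-1-yl)furan
Product: 5, (E)-3-(4-iodopent-3-en-1-yl)furan
Conditions: Cp2Zr(H)Cl (1.6 equiv), THF, 50 °C, 1 h; then I2, THF, −78 → 0 °C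
Reagents that add atoms: 4, iodine, II
Why: Schwartz hydrozirconation is a syn addition that, after equilibration with excess reagent, places Zr on the methyl-bearing carbon (about 9:1 or better; the minor regioisomer is removed after step 3), and iodinolysis proceeds with retention to give the E iodide.

Step 3
Reactants: 5, (E)-3-(4-iodopent-3-en-1-yl)furan; 6, (S)-2,2-dimethyl-5-oxo-1,3-dioxolane-4-acetic acid (L-malic acid acetonide)
Product: 7, (S)-5-[(E)-5-(furan-3-yl)-2-methylpent-2-en-1-yl]-2,2-dimethyl-1,3-dioxolan-4-one
Conditions: 6 (1.5 equiv), NHPI, DIC, DMF (ester in situ); then 5, NiCl2·6H2O (10 mol%), 2,2'-bipyridine, AgNO3 (30 mol%), LiCl, DMF, Mg(+)/RVC(−), constant current, about 3 F/mol, rt, undivided cell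
Reagents that add atoms: none
Why: Ni-electrocatalytic decarboxylative alkenylation (cathodic cross-electrophile coupling of a redox-active ester with an alkenyl iodide) forms C8–C9 with retention of alkene geometry; the C9 radical is β to the C10 stereocentre, which is therefore untouched.

Step 4
Reactants: 7, (S)-5-[(E)-5-(furan-3-yl)-2-methylpent-2-en-1-yl]-2,2-dimethyl-1,3-dioxolan-4-one
Product: 9, (S,E)-8-(furan-3-yl)-5-methyloct-5-en-1-yn-3-ol
Conditions: DIBAL-H (1.1 equiv), CH2Cl2, −78 °C; then MeOH, K2CO3, 8, −78 °C → rt
Reagents that add atoms: 8, dimethyl (1-diazo-2-oxopropyl)phosphonate (Ohira–Bestmann reagent), COP(=O)(OC)C(=[N+]=[N-])C(C)=O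
Why: Half-reduction of the dioxolanone gives a lactol that releases acetone in basic methanol, and Seyferth–Gilbert (Ohira–Bestmann) homologation of the α-hydroxy aldehyde gives the terminal alkyne with the C10–O bond never broken.

Step 5
Reactants: 9, (S,E)-8-(furan-3-yl)-5-methyloct-5-en-1-yn-3-ol
Product: 11, (S,E)-9-(furan-3-yl)-6-methylnon-6-en-2-yn-4-ol
Conditions: n-BuLi (2.05 equiv), THF, −78 °C; MeI (1.2 equiv), −78 → 0 °C
Reagents that add atoms: 10, iodomethane, CI
Why: Alkylation of the alkoxide/acetylide dianion occurs on carbon (acetylide alkylation), installing the C12 methyl without protecting the alcohol.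

Step 6
Reactants: 12, D-glutamic acid 5-tert-butyl ester, (R)-2-amino-5-(tert-butoxy)-5-oxopentanoic acid
Product: 14, (R)-5-(tert-butoxy)-2-hydroxy-5-oxopentanoic acid
Conditions: NaNO2, aq. AcOH, 0 °C → rt
Reagents that add atoms: 13, water, O
Why: Diazotisation of the α-amino acid gives the α-hydroxy acid with net retention (double inversion through the α-lactone), so C15 is taken directly from the purchased amino acid.

Step 7
Reactants: 14, (R)-5-(tert-butoxy)-2-hydroxy-5-oxopentanoic acid
Product: 16, tert-butyl (R)-5-(ethylsulfanyl)-4-hydroxy-5-oxopentanoate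
Conditions: EtSH (3 equiv), EDC·HCl, HOBt, CH2Cl2, 0 °C → rt
Reagents that add atoms: 15, ethanethiol, CCS
Why: Carbodiimide (Steglich-type) thioesterification through the HOBt ester activates the α-carboxyl for ketone synthesis without touching the stereocentre or the tert-butyl ester.

Step 8
Reactants: 16, tert-butyl (R)-5-(ethylsulfanyl)-4-hydroxy-5-oxopentanoate
Product: 18, 8-tert-butyl 1-ethyl (R)-5-hydroxy-4-oxooctanedioate
Conditions: 17 (3 equiv, 0.5 M in THF), PdCl2(PPh3)2 (5 mol%), toluene, rt
Reagents that add atoms: 17, (3-ethoxy-3-oxopropyl)zinc bromide, CCOC(=O)CC[Zn]Br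
Why: Fukuyama coupling (Pd-catalysed thioester–organozinc ketone synthesis) attaches C17–C19 at the ester oxidation level under non-basic conditions that tolerate the free α-hydroxyl and both esters.

Step 9
Reactants: 18, 8-tert-butyl 1-ethyl (R)-5-hydroxy-4-oxooctanedioate
Product: 21, tert-butyl (R)-4-acetoxy-4-[(S)-2-methyl-5-oxooxolan-2-yl]butanoate
Conditions: MeMgBr (2.3 equiv), THF, −78 → −20 °C; then Ac2O, DMAP, −20 °C → rt
Reagents that add atoms: 19, methylmagnesium bromide, C[Mg]Br; 20, acetic anhydride, CC(=O)OC(C)=O
Why: Cram-chelate (cyclic model) Grignard addition: the magnesium alkoxide of the α-hydroxy ketone forms a five-membered chelate and methyl attacks from the face of the C15 hydrogen, giving 16S; the tertiary alkoxide lactonises onto the ethyl ester and the secondary alkoxide is trapped as the acetate.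

Step 10
Reactants: 21, tert-butyl (R)-4-acetoxy-4-[(S)-2-methyl-5-oxooxolan-2-yl]butanoate
Product: 22, (R)-4-acetoxy-4-[(S)-2-methyl-5-oxooxolan-2-yl]butanoic acid
Conditions: TFA/CH2Cl2 (1:4), 0 °C → rt
Reagents that add atoms: none
Why: Acidolysis of the tert-butyl ester (loss of isobutene) frees the carboxylic acid; the acetate and lactone are stable, and because O15 is already acetylated the acid cannot lactonise.

Step 11
Reactants: 11, (S,E)-9-(furan-3-yl)-6-methylnon-6-en-2-yn-4-ol; 22, (R)-4-acetoxy-4-[(S)-2-methyl-5-oxooxolan-2-yl]butanoic acid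
Product: 23, 15-acetylirciformonin B
Conditions: 22 (1.5 equiv), NHPI, DIC, DMA (ester in situ); then 11 (1.0 equiv), NiBr2·glyme (10 mol%), 4,4'-di-tert-butyl-2,2'-bipyridine (12 mol%), 4CzIPN (2 mol%), Hantzsch ester (2 equiv), degassed DMA, 450 nm LEDs, 25 °C
Reagents that add atoms: none
Why: Proposed new method: photochemical Ni–H syn-hydroalkylation of an unprotected internal propargylic alcohol with a redox-active ester – photoreduced 4CzIPN (Hantzsch ester as terminal electron and proton donor) generates the C13 radical from the ester and low-valent Ni, protonation gives a Ni–H that adds syn across the alkyne with Ni on the less hindered methyl-bearing C12 (favoured sterically, as in hydrozirconation), the alkenyl–Ni captures the radical and reductive elimination forms C12–C13 with retention, so H and alkyl are cis and the alkene is E, with no stereocentre touched; the closest known reaction types are NiH (or CuH/Ni) hydroalkylation of alkynes with alkyl halides, photoredox/Ni decarboxylative hydroalkylation of terminal alkynes, and photochemical Ni/Hantzsch-ester coupling of NHPI esters with vinyl halides.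

## Compound list

1 | 3-(furan-3-yl)propanoic acid | OC(=O)CCc1ccoc1 | starting material
2 | prop-1-yn-1-ylmagnesium bromide | CC#C[Mg]Br | starting material
3 | 3-(pent-3-yn-1-yl)furan | CC#CCCc1ccoc1 | intermediate
4 | iodine | II | starting material
5 | (E)-3-(4-iodopent-3-en-1-yl)furan | C/C(I)=C\CCc1ccoc1 | intermediate
6 | (S)-2,2-dimethyl-5-oxo-1,3-dioxolane-4-acetic acid (L-malic acid acetonide) | CC1(C)O[C@@H](CC(=O)O)C(=O)O1 | starting material
7 | (S)-5-[(E)-5-(furan-3-yl)-2-methylpent-2-en-1-yl]-2,2-dimethyl-1,3-dioxolan-4-one | CC1(C)O[C@@H](C/C(C)=C/CCc2ccoc2)C(=O)O1 | intermediate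
8 | dimethyl (1-diazo-2-oxopropyl)phosphonate | COP(=O)(OC)C(=[N+]=[N-])C(C)=O | starting material
9 | (S,E)-8-(furan-3-yl)-5-methyloct-5-en-1-yn-3-ol | C#C[C@@H](O)C/C(C)=C/CCc1ccoc1 | intermediate
10 | iodomethane | CI | starting material
11 | (S,E)-9-(furan-3-yl)-6-methylnon-6-en-2-yn-4-ol | CC#C[C@@H](O)C/C(C)=C/CCc1ccoc1 | intermediate
12 | D-glutamic acid 5-tert-butyl ester, (R)-2-amino-5-(tert-butoxy)-5-oxopentanoic acid | N[C@H](CCC(=O)OC(C)(C)C)C(=O)O | starting material
13 | water | O | starting material
14 | (R)-5-(tert-butoxy)-2-hydroxy-5-oxopentanoic acid | O[C@H](CCC(=O)OC(C)(C)C)C(=O)O | intermediate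
15 | ethanethiol | CCS | starting material
16 | tert-butyl (R)-5-(ethylsulfanyl)-4-hydroxy-5-oxopentanoate | CCSC(=O)[C@H](O)CCC(=O)OC(C)(C)C | intermediate
17 | (3-ethoxy-3-oxopropyl)zinc bromide | CCOC(=O)CC[Zn]Br | starting material
18 | 8-tert-butyl 1-ethyl (R)-5-hydroxy-4-oxooctanedioate | CCOC(=O)CCC(=O)[C@H](O)CCC(=O)OC(C)(C)C | intermediate
19 | methylmagnesium bromide | C[Mg]Br | starting material
20 | acetic anhydride | CC(=O)OC(C)=O | starting material
21 | tert-butyl (R)-4-acetoxy-4-[(S)-2-methyl-5-oxooxolan-2-yl]butanoate | CC(=O)O[C@H](CCC(=O)OC(C)(C)C)[C@]1(C)CCC(=O)O1 | intermediate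
22 | (R)-4-acetoxy-4-[(S)-2-methyl-5-oxooxolan-2-yl]butanoic acid | CC(=O)O[C@H](CCC(=O)O)[C@]1(C)CCC(=O)O1 | intermediate
23 | 15-acetylirciformonin B, (1R,4E,6S,8E)-11-(furan-3-yl)-6-hydroxy-4,8-dimethyl-1-[(2S)-2-methyl-5-oxooxolan-2-yl]undeca-4,8-dien-1-yl acetate | CC(=O)O[C@H](CC/C(C)=C/[C@@H](O)C/C(C)=C/CCc1ccoc1)[C@]1(C)CCC(=O)O1 | target

## Summary

Total steps: 11 (in situ NHPI-ester formation not counted separately).
Longest linear sequence: 6 steps (1→2→3→4→5→11, or 6→7→8→9→10→11).

Steps most likely to fail:

1. Step 11 (proposed new method). Risks are wrong Ni–H regiochemistry, hydrodecarboxylation of the radical, or O-acylation of the free C10–OH by the active ester. Fallback (known chemistry): hydrozirconation–iodination of 11 (Cp2Zr(H)Cl, 2.2 equiv; I2), which puts iodine on the methyl-bearing carbon to give the (E)-2-iodoalkenol, then the Ni-electrocatalytic decarboxylative alkenylation of step 3 with the NHPI ester of 22.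

2. Step 4. The free α-hydroxy aldehyde may epimerise or dimerise in K2CO3/MeOH. Fallback: open 7 with MeNHOMe·HCl/i-PrMgCl to the α-hydroxy Weinreb amide, TBS-protect, reduce with DIBAL-H to the α-silyloxy aldehyde, then Corey–Fuchs (CBr4/PPh3; n-BuLi then MeI) to give the TBS ether of 11 directly, and TBAF. This replaces steps 4–5 with a protected-aldehyde dibromo-olefination route.

3. Step 9. Risks are erosion of chelate control, epimerisation of α-ketol 18, or the C15 alkoxide closing onto the tert-butyl ester. Fallback: build C16 by hydroxyl-directed epoxidation instead. Convert 16 with Me2CuLi to the α-hydroxy methyl ketone, methylenate (Ph3P=CH2) to the 1,1-disubstituted allylic alcohol, and epoxidise with VO(acac)2/t-BuOOH (erythro-selective through A1,2 strain, which gives the same 15R,16S relationship). Then open the epoxide CH2 with sodio diethyl malonate, lactonise, decarbethoxylate (Krapcho) and acetylate to reach 21.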